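An easy thing to take from a run is a slope, so we start with target in the west run, which is this flask followed so far.

- west: solid substrate 0.20 M; coupling partner 1.2 equiv; the very flask that is asked about, followed so far
- flask: solid substrate 0.20 M; coupling partner 1.20 equiv; time 1.5 h

west run (percent of the solid substrate charged)

| time / min | target / % | dissolved substrate / % |
|---|---|---|
| 1.33 | 0 | 4.8 |
| 2.50 | 0.3 | 8.2 |
| 5.00 | 2.0 | 14.1 |
| 10.0 | 4.7 | 23.1 |
| 20.0 | 10.2 | 30.1 |

(scatter of a reading: 0.5 percentage points)

- given per volume of solution although it is solid: solid substrate
- at the start none of the solid substrate is in solution
- dissolved substrate means what is dissolved; the solid is not counted in it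

- how much target there is at 1.5 h, in percent of the solid substrate charged
- concentration of dissolved substrate in solution at 1.5 h, in percent of saturation

Target rises 2.7 percentage points in the 5.00 min up to 10.0 min, then 5.5 points in the next 10.0 min, so the slope holds while dissolved substrate climbs. The forecast's author takes that steady slope forward and reads the reaction “as if a saturated catalyst were limiting”. The forecast is 45 % of target (range 36 % to 52 %) and 80 % of saturation (range 62 % to 92 %).

I divide each slope by the mean [dissolved substrate] instead. This gives a pseudo-first-order coefficient, which should follow [coupling partner]. It falls from 0.0290 min⁻¹ to 0.0207 min⁻¹, a decay constant of 0.0453 min⁻¹. That makes 15.3 min the half-life of the coupling coefficient. With a scatter of 0.5 points on such small rises this is a weak reading, and it does not exclude the forecast's steady rate.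

Still, I commit to it. I hold [dissolved substrate] at its last reading, so the rate integrates in closed form: the last target, plus the last coefficient times [dissolved substrate] over the decay constant, times one minus the exponential of the remaining time. That gives 20.7 % of target.

The flask gives 17.2 % of target and 36.3 % of saturation, under the forecast's low end and nearer my figure. The dispute goes to the falling coefficient, and the straight line keeps the span where it was read, up to 20.0 min.

    solid substrate ⇌ dissolved substrate, rate k1*(cs1 - [dissolved substrate]) while solid is left; crystals form when [dissolved substrate] > cs1 (solubility = 0.110 M, k = 0.0680 min⁻¹)
    dissolved substrate + coupling partner → target (k = 0.250 L mol⁻¹ min⁻¹)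
    2 dissolved substrate → side product (k = 0.190 L mol⁻¹ min⁻¹)
    2 coupling partner → homo dimer (k = 0.100 L mol⁻¹ min⁻¹)
    coupling partner → decomposed reagent (k = 0.0400 min⁻¹)

The half-life read above fits 5.88 times into 1.5 h, and by then the flask holds 0.38 % of its coupling partner, while dissolved substrate goes to side product 66 times as fast as to target. In the flask, target stands at 17.3 % after 15.0 h. The neighbour charged with 3.00 equiv of coupling partner reaches 1.5 h with 0.24 % of its partner left, and it gives 27.0 % of target.

The earlier runs and the new flask were generated by integration for substances that don't exist.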